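## Structural features

The target is a spiro[5.5]undecadiene of the chamigrene type: two cyclohexene rings share the quaternary carbon C6, ring A running from C1 to C5 and ring B from C7 to C11. Ring A carries the methyl-bearing C1=C2 alkene directly on C6, an allylic secondary alcohol at C3, a secondary bromide at C4 and the gem-dimethyl carbon C5, so C5 and C6 are vicinal quaternary carbons. Ring B holds a tetrasubstituted alkenyl bromide, C9(Me)=C10(Br), and C6 is stereogenic only because its two ring B arms differ one atom further out (C11 leads to C10, C7 leads to C8). C3 and C4 are adjacent stereocentres with oxygen and bromine trans and both pseudo-equatorial (hydroxyl on the C7 face, bromine on the C11 face), C4 is insulated from C6 by C5, and all three centres are S. Fragile points are the allylic alcohol (ionization), the trans bromohydrin (epoxide closure with base), the alkenyl bromide toward low-valent metals and, on the way, an acid-labile enol ether. The C4 bromide is neopentyl and cannot be introduced by substitution, so it must come from an electrophilic bromine source and an enol derivative of a C3 ketone. The real difficulty is the absolute configuration of the crowded spiro centre and its relay to C4 and C3. The key step exploits two facts: the C1=C2 alkene sits on C6, which is what an alkenylpalladium leaves when it adds across a ring B alkene, and in a 1,4-diene precursor C7 is sp2 while C11 is sp3.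

## Logic of the disconnections

21 from 19 (through 20): the C3–O bond is cut and re-formed with inversion. Hydride delivery to the C3 ketone of 18 is expected on the C7 face, which leaves oxygen cis to bromine, whereas the target needs it trans. An SN2 exchange at C3 separates the C3 configuration from that facial preference. The forward step must invert without ionizing the allylic C–O bond and must free the alcohol without epoxide closure.

19 from 18: the C3–H bond is cut, returning C3 to a ketone. C3 is then no stereocentre, and the C4 bromide sits α to a carbonyl, the only position from which it can be made. The forward step must be a 1,2-reduction on one face that leaves both C–Br bonds alone.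

18 from 16 (through 17): the C4–Br bond is cut. C4 is flanked by the quaternary C5, so only electrophilic bromination of the C3–C4 enol derivative is realistic. This leaves a compound with C6 as its single stereocentre. The forward step needs kinetic enolization at C4 rather than at the C1 methyl group, and a facial choice relayed from C6 alone.

16 from 15, 14 and 13: the C10–Br bond is traced back to a C10–O bond of a regiodefined enol derivative, and the C8–H bond is cut to reveal the ring B enone. The tetrasubstituted C9=C10 position is thereby fixed by conjugate reduction and never by equilibration. The forward steps must reduce the ring B enone in the presence of the ring A enone and exchange a hindered alkenyl triflate for bromide.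

13 from 12: the C10 carbonyl is masked as its methyl enol ether and the C7–H bond is cut, giving the 1-methoxy-1,3-diene. Ring B then is exactly what a β-hydride elimination leaves behind. The forward step is a simple hydrolysis that must end at the conjugated enone.

12 from 11: the C1–C6 bond is cut, opening ring A and removing the only stereocentre. The precursor is achiral and contains a Z alkenyl iodide and a 1,4-diene. The forward step must form a quaternary spiro carbon next to C5, in the 6-exo mode, on one enantiotopic face.

11 from 10, and 10 from 8 and 9: the C1–I and C2–H bonds are cut to an ynone, then the C2–C3 bond is cut to an N-methoxy-N-methylamide and a propynyl nucleophile. The forward steps need anti addition of HI under conditions the enol ether survives, and mono-addition to the amide.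

8 from 6 (through 7), and 6 from 5: the amide C–N bond is cut to the acid, and four ring C–H bonds are cut to return the diene to an anisole. The forward Birch reduction must leave the three donor-substituted carbons sp2, and the acid must be handled without hydrolysing the enol ether.

5 from 4, and 4 from 1 and 2 (through 3): one carboxyl carbon is restored and the aryl–C5 bond is cut. Two purchasable pieces result, and the quaternary C5 is made by conjugate addition to a doubly activated alkene.

## Other disconnections considered

Alternative 1: The cut lies inside ring A, at C1–C2 and C3–C4. C2 and C3 come from ethoxyacetylene A3, and the rest of ring A from the spirocyclobutanone (4R)-3,3-dimethylspiro[3.5]nonane-1,6-dione 6-(ethylene ketal) A2. Forward, a zerovalent nickel catalyst would join the carbonyl carbon of A2 to the alkyne, cleave the strained C1–C4 bond by β-carbon elimination and close the vinylogous ester (6R)-3-ethoxy-5,5-dimethylspiro[5.5]undec-2-ene-1,10-dione 10-(ethylene ketal) A1 by reductive elimination.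
- In its favour: the spiro carbon is quaternary before the key step, strain release drives the step, and the 1,3-oxygen pattern of A1 is what methyl addition at C1 and acid transposition need to reach the C1-methyl C3-enone.
- Against it here: the stereocentre is only moved, since A2 must be made as one enantiomer although its two arms differ as remotely as in the target. A terminal ynol ether tends to oligomerize on zerovalent nickel. The insertion regiochemistry and the choice between the C1–C4 and C1–C6 bonds are not secured. Ring B arrives without the C9 methyl group.
- Comparison: A1 and 12 are equals in leaving a C10 carbonyl equivalent to be turned into the alkenyl bromide. A1 is the better in ring A, which is delivered without a second enone. On mechanism the Heck closure creates and controls the spiro centre in one catalytic event, which the ring expansion cannot. On step economy the alternative should be longer, because of the asymmetric synthesis of A2 and the extra methylation of ring B.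

Alternative 2: The cut is the C6–C11 bond. The precursor 4-[(3E)-4-bromo-5-chloro-3-methylpent-3-en-1-yl]-3,5-dimethylphenol A5 would be built on 3,5-dimethylphenol A6. Its phenoxide would attack the allylic chloride carbon through the para carbon and give the dienone 10-bromo-1,5,9-trimethylspiro[5.5]undeca-1,4,9-trien-3-one A4.
- In its favour: no transition metal is needed, and ring B arrives complete with methyl group and alkenyl bromide, so the four steps from enol ether to bromide of the chosen plan disappear. On this point and on step count the alternative is the better plan.
- Against it here: A4 is achiral and has one methyl group too few at C5. A conjugate methyl addition to one of the two enantiotopic dienone arms would make C5 the gem-dimethyl carbon, make C6 stereogenic and lead directly to 16. That addition must build a quaternary carbon next to the spiro carbon and must tell apart two arms that differ only through C7 and C11. The dienone is also open to dienone–phenol rearrangement, and closure of a six-membered spiro ring at a para carbon flanked by two methyl groups is slow.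
- Comparison: both plans rest on the same remote C7/C11 difference and are equals there. Enantioface selection in a ring-forming insertion has closer precedent than enantiotopic-arm selection in so crowded a conjugate addition, so the chosen plan is the safer in stereocontrol and the alternative the shorter.

Alternative 3: The cuts are C9–C10 and C10–C11, so C10 is inserted as a one-carbon unit. Dibromocarbene A9 would add to the C9=C11 alkene of (5R)-2,6,10,10-tetramethylspiro[4.5]deca-1,6-dien-8-one A8. The dibromocyclopropane would open with loss of bromide, and bromide return would give (6R,11S)-10,11-dibromo-1,5,5,9-tetramethylspiro[5.5]undeca-1,9-dien-3-one A7.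
- In its favour: C10 and its bromine are installed in one operation with unambiguous regiochemistry, which is better than the enone, triflate and bromide sequence. The absolute configuration would come from a chiral-pool cyclohexene, an equal or better guarantee if the relay to C6 is complete. A7 carries the ring A enone of 16, so the endgame would be the same.
- Against it here: the carbene is generated with strong base in the presence of an enolizable enone. The extra allylic bromide at C11 must be removed without allylic transposition and without loss of the alkenyl bromide. The spiro centre of A8 must be set by a carbene cyclization whose fidelity relative to the chiral-pool centre is uncertain.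
- Comparison: the alternative is equal in the endgame and better in the making of the alkenyl bromide. It is weaker in the control of C6 and probably longer before its key step.

Key step: step 7

Remark on numbering: the locants of the target (ring A C1–C5, spiro carbon C6, ring B C7–C11) are kept for all spirocyclic intermediates and for the corresponding atoms of their precursors.

Remark on the ligand: the sense of induction of BINAP in step 7 cannot be derived with certainty for this substrate. The route is written for the enantiomer that favours the (6S) trienone, and the first cyclization shows which one that is.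

## Route

Step 1
Reactants: 1 4-bromo-2-methoxy-1-methylbenzene; 2 2,2-dimethyl-5-(propan-2-ylidene)-1,3-dioxane-4,6-dione
Product: 4 5-[2-(3-methoxy-4-methylphenyl)propan-2-yl]-2,2-dimethyl-1,3-dioxane-4,6-dione, via (3-methoxy-4-methylphenyl)magnesium bromide 3 (not isolated)
Conditions: Mg, I2 (cat.), THF, reflux; then 2, THF, 0 °C to rt; aq. NH4Cl
Reagents that add atoms: none
Why: Magnesium insertion gives the aryl Grignard reagent 3, which adds in conjugate fashion to the doubly activated alkylidene malonate 2; the stabilized enolate does not react further, and the benzylic quaternary carbon (later C5) is formed without a stereocentre.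

Step 2
Reactants: 4 5-[2-(3-methoxy-4-methylphenyl)propan-2-yl]-2,2-dimethyl-1,3-dioxane-4,6-dione
Product: 5 3-(3-methoxy-4-methylphenyl)-3-methylbutanoic acid
Conditions: DMF/H2O (10:1), 100 °C
Reagents that add atoms: water, O
Why: Hydrolysis–decarboxylation of a cyclic acylal: water opens the ring, acetone is lost and the malonic acid decarboxylates at this temperature, which avoids the saponification and hot neat decarboxylation a diethyl malonate would need.

Step 3
Reactants: 5 3-(3-methoxy-4-methylphenyl)-3-methylbutanoic acid
Product: 6 3-(5-methoxy-4-methylcyclohexa-1,4-dien-1-yl)-3-methylbutanoic acid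
Conditions: Li, NH3 (l), THF, t-BuOH, −78 °C to −33 °C; NH4Cl; extraction at pH 5–6, 0 °C
Reagents that add atoms: none
Why: Birch reduction of the lithium carboxylate: the three donor-substituted ring carbons stay sp2, so the two unsubstituted para-related positions are protonated and the 1,4-diene carries the enol ether at the future C10 and the tether on the future C6. The carboxylate is not reduced, and the acid is liberated cold at pH 5–6 to spare the enol ether.

Step 4
Reactants: 6 3-(5-methoxy-4-methylcyclohexa-1,4-dien-1-yl)-3-methylbutanoic acid
Product: 8 N-methoxy-3-(5-methoxy-4-methylcyclohexa-1,4-dien-1-yl)-N,3-dimethylbutanamide, via acyl imidazole 7 (not isolated)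
Conditions: CDI, CH2Cl2, 0 °C to rt; then MeNH(OMe)·HCl, rt
Reagents that add atoms: N,O-dimethylhydroxylamine hydrochloride, CNOC.Cl
Why: Amide coupling through the acyl imidazole 7; the imidazole set free buffers the hydrochloride, so the enol ether never meets a strong acid, as it would on an acid chloride route.

Step 5
Reactants: 8 N-methoxy-3-(5-methoxy-4-methylcyclohexa-1,4-dien-1-yl)-N,3-dimethylbutanamide; 9 1-propynylmagnesium bromide
Product: 10 6-(5-methoxy-4-methylcyclohexa-1,4-dien-1-yl)-6-methylhept-2-yn-4-one
Conditions: 9 (0.5 M in THF), THF, −20 °C to 0 °C; inverse quench into cold aq. NH4Cl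
Reagents that add atoms: none
Why: Weinreb ketone synthesis: the magnesium chelate of the mono-adduct is stable until work-up, so no tertiary alcohol forms, and the cold inverse quench keeps the liberated hydroxylamine from adding to the ynone.

Step 6
Reactants: 10 6-(5-methoxy-4-methylcyclohexa-1,4-dien-1-yl)-6-methylhept-2-yn-4-one
Product: 11 (2Z)-2-iodo-6-(5-methoxy-4-methylcyclohexa-1,4-dien-1-yl)-6-methylhept-2-en-4-one
Conditions: LiI, AcOH (1.1 equiv each), MeCN, 0 °C to rt, dark
Reagents that add atoms: lithium iodide, [Li+].[I-]
Why: Conjugate hydroiodination of an ynone: iodide adds to the β-carbon and the allenolate is protonated anti, giving under kinetic control the Z isomer with iodine cis to the carbonyl tether. One equivalent of acetic acid in acetonitrile is far less acidic than neat acetic acid and should leave the tetrasubstituted enol ether intact.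

Step 7
Reactants: 11 (2Z)-2-iodo-6-(5-methoxy-4-methylcyclohexa-1,4-dien-1-yl)-6-methylhept-2-en-4-one
Product: 12 (6S)-10-methoxy-1,5,5,9-tetramethylspiro[5.5]undeca-1,7,9-trien-3-one
Conditions: Pd2(dba)3·CHCl3 (5 mol %), BINAP (12 mol %, the enantiomer that gives (6S)-12), Ag3PO4 (2 equiv), NMP, 70 °C
Reagents that add atoms: none
Why: Zerovalent palladium inserts into the C–I bond of 11 with retention of the Z geometry, and Ag3PO4 removes iodide, so a cationic alkenylpalladium carrying the chelating bisphosphine binds the ring alkene C6=C7. Syn migratory insertion puts C1 on the substituted carbon C6 and palladium on C7, which closes ring A in the 6-exo-trig mode; the 7-endo mode would need attack at C7 and is disfavoured by the short tether, bent toward C6 by the C5 gem-dimethyl group. C6 is now quaternary, so the only syn β-hydrogen lies on C8, and elimination gives the C7=C8 alkene conjugated with the enol ether. The closest known reaction type is the asymmetric intramolecular Heck cyclization of alkenyl and aryl halides or triflates that creates all-carbon quaternary and spiro centres under cationic conditions. The single new stereocentre C6 is controlled by the ligand: 11 is achiral, the two faces of C6=C7 are enantiotopic, and the chiral pocket must tell the flat C7–H side from the C11 methylene side during insertion. The step needs regioselective 6-exo insertion, secured by tether length and the Thorpe–Ingold effect, and suppression of H–Pd re-addition that would isomerize the skipped diene, secured by Ag3PO4 acting as halide scavenger and base. The product cannot aromatize because C6 is fully substituted.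

Step 8
Reactants: 12 (6S)-10-methoxy-1,5,5,9-tetramethylspiro[5.5]undeca-1,7,9-trien-3-one
Product: 13 (6R)-1,5,5,9-tetramethylspiro[5.5]undeca-1,8-diene-3,10-dione
Conditions: 1 M HCl, THF, rt
Reagents that add atoms: water, O
Why: Acid hydrolysis of a 1-methoxy-1,3-diene: protonation at the diene terminus C7 gives the conjugated oxocarbenium ion, and water releases methanol and the ring B 2-methylcyclohex-2-enone. C6 is untouched; its descriptor becomes R only because the ranking of C7 and C11 is reversed.

Step 9
Reactants: 13 (6R)-1,5,5,9-tetramethylspiro[5.5]undeca-1,8-diene-3,10-dione
Product: 14 (6R)-10-{[dimethyl(phenyl)silyl]oxy}-1,5,5,9-tetramethylspiro[5.5]undeca-1,9-dien-3-one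
Conditions: [(Ph3P)CuH]6 (3 mol %), PhMe2SiH (1.1 equiv), toluene, rt
Reagents that add atoms: dimethylphenylsilane, C[SiH](C)c1ccccc1
Why: Copper-catalysed 1,4-hydrosilylation (conjugate reduction): [(Ph3P)CuH]6 delivers hydride to C8 of the β-unsubstituted ring B enone, and silyl transfer gives the regiodefined tetrasubstituted silyl enol ether. The ring A enone is β,β-disubstituted with its β-carbon on the quaternary C6 and is not reached; 1,2-reduction of either carbonyl, the weakness of a bulky borohydride with two enones present, is not expected.

Step 10
Reactants: 14 (6R)-10-{[dimethyl(phenyl)silyl]oxy}-1,5,5,9-tetramethylspiro[5.5]undeca-1,9-dien-3-one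
Product: 15 (6R)-1,5,5,9-tetramethyl-3-oxospiro[5.5]undeca-1,9-dien-10-yl trifluoromethanesulfonate
Conditions: CsF, PhNTf2, DME, rt
Reagents that add atoms: N-phenylbis(trifluoromethanesulfonimide), O=S(=O)(N(c1ccccc1)S(=O)(=O)C(F)(F)F)C(F)(F)F
Why: Enol triflate formation from a regiodefined enol silane: fluoride frees the cesium enolate, which is O-sulfonylated before it can equilibrate, so the C9=C10 position of the alkene is kept.

Step 11
Reactants: 15 (6R)-1,5,5,9-tetramethyl-3-oxospiro[5.5]undeca-1,9-dien-10-yl trifluoromethanesulfonate
Product: 16 (6R)-10-bromo-1,5,5,9-tetramethylspiro[5.5]undeca-1,9-dien-3-one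
Conditions: Ni(cod)2 (10 mol %), LiBr (2 equiv), DMA/THF (1:3), rt
Reagents that add atoms: lithium bromide, [Li+].[Br-]
Why: Nickel-catalysed conversion of an enol triflate into an alkenyl halide: oxidative addition to zerovalent nickel, triflate–bromide exchange at the metal and C–Br bond formation proceed at room temperature, with the enone and the quaternary centre as spectators.

Step 12
Reactants: 16 (6R)-10-bromo-1,5,5,9-tetramethylspiro[5.5]undeca-1,9-dien-3-one
Product: 18 (4S,6S)-4,10-dibromo-1,5,5,9-tetramethylspiro[5.5]undeca-1,9-dien-3-one, via trimethylsilyl dienol ether 17 (not isolated)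
Conditions: LiN(iPr)2, Me3SiCl, THF, −78 °C; then NBS, −78 °C to 0 °C
Reagents that add atoms: N-bromosuccinimide, O=C1CCC(=O)N1Br
Why: Kinetic α′-deprotonation with in situ silylation gives the cross-conjugated silyl dienol ether 17, whose C4 terminus is brominated by NBS (α-bromination of a silyl enol ether). The new centre C4 is under substrate control from the spiro centre alone, C7 against C11 being the only difference between the faces, so both C4 epimers must be expected. 18 (bromine on the C11 face) is separated by chromatography, and the other epimer is converted into 18 by the enolate protonation given under the uncertain steps.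

Step 13
Reactants: 18 (4S,6S)-4,10-dibromo-1,5,5,9-tetramethylspiro[5.5]undeca-1,9-dien-3-one
Product: 19 (3R,4S,6S)-4,10-dibromo-1,5,5,9-tetramethylspiro[5.5]undeca-1,9-dien-3-ol
Conditions: iBu2AlH, CH2Cl2, −78 °C
Reagents that add atoms: none
Why: 1,2-Reduction of an enone by iBu2AlH: in the half-chair with bromine pseudo-equatorial, the pseudo-axial C5 methyl group shields the C11 face of the carbonyl. Hydride therefore arrives on the C7 face, and the hydroxyl ends pseudo-axial on the C11 face, cis to bromine (3R); the C–Br bonds are inert at this temperature.

Step 14
Reactants: 19 (3R,4S,6S)-4,10-dibromo-1,5,5,9-tetramethylspiro[5.5]undeca-1,9-dien-3-ol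
Product: 21 (3S,4S,6S)-4,10-dibromo-1,5,5,9-tetramethylspiro[5.5]undeca-1,9-dien-3-ol, via inverted chloroacetate 20 (not isolated)
Conditions: PPh3, DIAD, ClCH2CO2H, toluene, 0 °C to rt; then MeOH, K2CO3, 0 °C
Reagents that add atoms: chloroacetic acid, OC(=O)CCl
Why: Mitsunobu reaction: the oxyphosphonium ion at C3 is displaced by chloroacetate from the open C7 face with inversion (SN2), which sets 3S trans to bromine; SN2′ attack is blocked at the fully substituted C1, and the pseudo-equatorial bromine cannot participate. Brief carbonate-catalysed methanolysis of the labile chloroacetate frees the alcohol before the trans bromohydrin can close to an epoxide, which would need the strained diaxial conformer.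

## Compound list

1 | 4-bromo-2-methoxy-1-methylbenzene | COc1cc(Br)ccc1C | starting material
2 | 2,2-dimethyl-5-(propan-2-ylidene)-1,3-dioxane-4,6-dione | CC(C)=C1C(=O)OC(C)(C)OC1=O | starting material
3 | (3-methoxy-4-methylphenyl)magnesium bromide | COc1cc([Mg]Br)ccc1C | intermediate
4 | 5-[2-(3-methoxy-4-methylphenyl)propan-2-yl]-2,2-dimethyl-1,3-dioxane-4,6-dione | COc1cc(ccc1C)C(C)(C)C1C(=O)OC(C)(C)OC1=O | intermediate
5 | 3-(3-methoxy-4-methylphenyl)-3-methylbutanoic acid | COc1cc(ccc1C)C(C)(C)CC(=O)O | intermediate
6 | 3-(5-methoxy-4-methylcyclohexa-1,4-dien-1-yl)-3-methylbutanoic acid | OC(=O)CC(C)(C)C1=CCC(C)=C(OC)C1 | intermediate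
7 | 1-[3-(5-methoxy-4-methylcyclohexa-1,4-dien-1-yl)-3-methylbutanoyl]-1H-imidazole | O=C(CC(C)(C)C1=CCC(C)=C(OC)C1)n1ccnc1 | intermediate
8 | N-methoxy-3-(5-methoxy-4-methylcyclohexa-1,4-dien-1-yl)-N,3-dimethylbutanamide | CON(C)C(=O)CC(C)(C)C1=CCC(C)=C(OC)C1 | intermediate
9 | 1-propynylmagnesium bromide | CC#C[Mg]Br | starting material
10 | 6-(5-methoxy-4-methylcyclohexa-1,4-dien-1-yl)-6-methylhept-2-yn-4-one | CC#CC(=O)CC(C)(C)C1=CCC(C)=C(OC)C1 | intermediate
11 | (2Z)-2-iodo-6-(5-methoxy-4-methylcyclohexa-1,4-dien-1-yl)-6-methylhept-2-en-4-one | C/C(I)=C/C(=O)CC(C)(C)C1=CCC(C)=C(OC)C1 | intermediate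
12 | (6S)-10-methoxy-1,5,5,9-tetramethylspiro[5.5]undeca-1,7,9-trien-3-one | CC1=CC(=O)CC(C)(C)[C@]12C=CC(C)=C(OC)C2 | intermediate
13 | (6R)-1,5,5,9-tetramethylspiro[5.5]undeca-1,8-diene-3,10-dione | CC1=CC(=O)CC(C)(C)[C@]12CC=C(C)C(=O)C2 | intermediate
14 | (6R)-10-{[dimethyl(phenyl)silyl]oxy}-1,5,5,9-tetramethylspiro[5.5]undeca-1,9-dien-3-one | CC1=CC(=O)CC(C)(C)[C@]12CCC(C)=C(O[Si](C)(C)c3ccccc3)C2 | intermediate
15 | (6R)-1,5,5,9-tetramethyl-3-oxospiro[5.5]undeca-1,9-dien-10-yl trifluoromethanesulfonate | CC1=CC(=O)CC(C)(C)[C@]12CCC(C)=C(OS(=O)(=O)C(F)(F)F)C2 | intermediate
16 | (6R)-10-bromo-1,5,5,9-tetramethylspiro[5.5]undeca-1,9-dien-3-one | CC1=CC(=O)CC(C)(C)[C@]12CCC(C)=C(Br)C2 | intermediate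
17 | (6S)-{[10-bromo-1,5,5,9-tetramethylspiro[5.5]undeca-1,3,9-trien-3-yl]oxy}trimethylsilane | CC1=CC(O[Si](C)(C)C)=CC(C)(C)[C@]12CCC(C)=C(Br)C2 | intermediate
18 | (4S,6S)-4,10-dibromo-1,5,5,9-tetramethylspiro[5.5]undeca-1,9-dien-3-one | CC1=CC(=O)[C@@H](Br)C(C)(C)[C@]12CCC(C)=C(Br)C2 | intermediate
19 | (3R,4S,6S)-4,10-dibromo-1,5,5,9-tetramethylspiro[5.5]undeca-1,9-dien-3-ol | CC1=C[C@@H](O)[C@@H](Br)C(C)(C)[C@]12CCC(C)=C(Br)C2 | intermediate
20 | (3S,4S,6S)-4,10-dibromo-1,5,5,9-tetramethylspiro[5.5]undeca-1,9-dien-3-yl chloroacetate | CC1=C[C@H](OC(=O)CCl)[C@@H](Br)C(C)(C)[C@]12CCC(C)=C(Br)C2 | intermediate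
21 | (3S,4S,6S)-4,10-dibromo-1,5,5,9-tetramethylspiro[5.5]undeca-1,9-dien-3-ol | CC1=C[C@H](O)[C@@H](Br)C(C)(C)[C@]12CCC(C)=C(Br)C2 | target

## Step count and uncertain steps

Total step count: 14. Longest linear sequence: 14 steps, from 1 to 21; 2 and 9 are purchased.

Step 7 (key step). The most likely failure is incomplete enantiofacial discrimination in the migratory insertion, because the ligand must read a difference that lies one atom away from C6. A second risk is slow insertion at a carbon that becomes quaternary next to C5, which gives H–Pd species time to move the skipped diene into conjugation. The fallback replaces catalyst control of the absolute configuration by a resolution folded into the last step. It sets out from 19 of insufficient enantiomeric purity. The Mitsunobu inversion is run with (2S)-2-methoxy-2-phenylacetic acid in place of chloroacetic acid. This gives (3S,4S,6S)-4,10-dibromo-1,5,5,9-tetramethylspiro[5.5]undeca-1,9-dien-3-yl (2S)-2-methoxy-2-phenylacetate F1 from 19, and the diastereomer (3R,4R,6R)-4,10-dibromo-1,5,5,9-tetramethylspiro[5.5]undeca-1,9-dien-3-yl (2S)-2-methoxy-2-phenylacetate F2 from the mirror-image skeleton. The two are separated by crystallization or chromatography, and methanolysis of F1 (K2CO3, MeOH, 0 °C) comes back to the route at 21.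

Step 12. The most likely failure is unselective approach of the brominating agent to the two faces of the C3–C4 enol ether, since C7 and C11 are both methylene groups and the relay passes through C5. The fallback uses protonation in place of bromination as the face-selecting event. It sets out from 16. The bromination is run as before, and the unwanted epimer (4R,6S)-4,10-dibromo-1,5,5,9-tetramethylspiro[5.5]undeca-1,9-dien-3-one F3, alone or mixed with 18, is deprotonated with LiN(SiMe3)2 in THF at −78 °C. The resulting lithium (6S)-4,10-dibromo-1,5,5,9-tetramethylspiro[5.5]undeca-1,3,9-trien-3-olate F4 has no β-hydrogen to eliminate and no second enolizable α-position. It is protonated at −78 °C with acetic acid. A proton then enters on the face that bromine preferred in step 12, so bromine is left on the opposite face, and the sequence comes back to the route at 18.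

Step 14. The most likely failures are ionization of the activated allylic oxygen with loss of configuration or allylic transposition, elimination toward C4, and epoxide closure during methanolysis. The fallback replaces the SN2 inversion by thermodynamic control of the C3 configuration. It sets out from 18, which is reduced under equilibrating Meerwein–Ponndorf–Verley conditions (Al(OiPr)3, 2-propanol, toluene, 60 °C). The pseudo-equatorial alcohol trans to bromine lacks the 1,3-diaxial contact between hydroxyl and C5 methyl that burdens 19, so it should be the favoured epimer. The fallback comes back to the route at 21 and makes no new compound (F0).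

Step 6. The most likely failures are protonation of the tetrasubstituted enol ether, with hydrolysis or migration of the diene, and drift of the Z iodide to the E isomer on long exposure to acid. The fallback builds the leaving group with base only. It sets out from 8, which is acylated onto the lithium enolate of acetone (LiN(iPr)2, THF, −78 °C) to give 6-(5-methoxy-4-methylcyclohexa-1,4-dien-1-yl)-6-methylheptane-2,4-dione F5. The chelated enolate (NaH, then PhNTf2, THF) is sulfonylated at the less hindered acetyl oxygen, and (2Z)-6-(5-methoxy-4-methylcyclohexa-1,4-dien-1-yl)-6-methyl-4-oxohept-2-en-2-yl trifluoromethanesulfonate F6 is separated from its regioisomer. F6 ionizes at palladium without Ag3PO4 and is cyclized with Pd(OAc)2, BINAP of the appropriate hand and K2CO3 in toluene at 60 °C, which comes back to the route at 12.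

Step 11. The most likely failure is stalled oxidative addition at the hindered tetrasubstituted alkenyl triflate, or diversion of the zerovalent nickel by the enone. The fallback goes through a tin intermediate. It sets out from 15, which is stannylated (Pd(PPh3)4, Me3SnSnMe3, LiCl, dioxane, 80 °C) to (6R)-1,5,5,9-tetramethyl-10-(trimethylstannyl)spiro[5.5]undeca-1,9-dien-3-one F7. Bromodestannylation with Br2 in CH2Cl2 at −78 °C comes back to the route at 16.

## Further compounds

F1 | step 7 | (3S,4S,6S)-4,10-dibromo-1,5,5,9-tetramethylspiro[5.5]undeca-1,9-dien-3-yl (2S)-2-methoxy-2-phenylacetate | CC1=C[C@H](OC(=O)[C@@H](OC)c3ccccc3)[C@@H](Br)C(C)(C)[C@]12CCC(C)=C(Br)C2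
F2 | step 7 | (3R,4R,6R)-4,10-dibromo-1,5,5,9-tetramethylspiro[5.5]undeca-1,9-dien-3-yl (2S)-2-methoxy-2-phenylacetate | CC1=C[C@@H](OC(=O)[C@@H](OC)c3ccccc3)[C@H](Br)C(C)(C)[C@@]12CCC(C)=C(Br)C2
F3 | step 12 | (4R,6S)-4,10-dibromo-1,5,5,9-tetramethylspiro[5.5]undeca-1,9-dien-3-one | CC1=CC(=O)[C@H](Br)C(C)(C)[C@]12CCC(C)=C(Br)C2
F4 | step 12 | lithium (6S)-4,10-dibromo-1,5,5,9-tetramethylspiro[5.5]undeca-1,3,9-trien-3-olate | CC1=CC([O-])=C(Br)C(C)(C)[C@]12CCC(C)=C(Br)C2.[Li+]
F0 | step 14 | none | none
F5 | step 6 | 6-(5-methoxy-4-methylcyclohexa-1,4-dien-1-yl)-6-methylheptane-2,4-dione | CC(=O)CC(=O)CC(C)(C)C1=CCC(C)=C(OC)C1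
F6 | step 6 | (2Z)-6-(5-methoxy-4-methylcyclohexa-1,4-dien-1-yl)-6-methyl-4-oxohept-2-en-2-yl trifluoromethanesulfonate | C/C(OS(=O)(=O)C(F)(F)F)=C/C(=O)CC(C)(C)C1=CCC(C)=C(OC)C1
F7 | step 11 | (6R)-1,5,5,9-tetramethyl-10-(trimethylstannyl)spiro[5.5]undeca-1,9-dien-3-one | CC1=CC(=O)CC(C)(C)[C@]12CCC(C)=C([Sn](C)(C)C)C2
A1 | alternative 1 | (6R)-3-ethoxy-5,5-dimethylspiro[5.5]undec-2-ene-1,10-dione 10-(ethylene ketal) | O=C1C=C(OCC)CC(C)(C)[C@]12CCCC3(OCCO3)C2
A2 | alternative 1 | (4R)-3,3-dimethylspiro[3.5]nonane-1,6-dione 6-(ethylene ketal) | O=C1CC(C)(C)[C@]12CCCC3(OCCO3)C2
A3 | alternative 1 | ethoxyacetylene | CCOC#C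
A4 | alternative 2 | 10-bromo-1,5,9-trimethylspiro[5.5]undeca-1,4,9-trien-3-one | CC1=CC(=O)C=C(C)C12CCC(C)=C(Br)C2
A5 | alternative 2 | 4-[(3E)-4-bromo-5-chloro-3-methylpent-3-en-1-yl]-3,5-dimethylphenol | Cc1cc(O)cc(C)c1CC/C(C)=C(Br)\CCl
A6 | alternative 2 | 3,5-dimethylphenol | Cc1cc(C)cc(O)c1
A7 | alternative 3 | (6R,11S)-10,11-dibromo-1,5,5,9-tetramethylspiro[5.5]undeca-1,9-dien-3-one | CC1=CC(=O)CC(C)(C)[C@]12CCC(C)=C(Br)[C@H]2Br
A8 | alternative 3 | (5R)-2,6,10,10-tetramethylspiro[4.5]deca-1,6-dien-8-one | CC1=CC(=O)CC(C)(C)[C@]12CCC(C)=C2
A9 | alternative 3 | dibromocarbene | Br[C]Br
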